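**Assumption:** the target is taken exactly as the SMILES reads: (2R,3S,4E)-3-hydroxy-5-[(2S,3R,3aR,7aR)-3-hydroxy-5-oxo-2,3,3a,7a-tetrahydro-5H-furo[3,2-b]pyran-2-yl]pent-4-en-2-yl benzoate, with all four substituents of the tetrahydrofuran ring cis.

## Retrosynthetic overview

1. 15 ⇐ tetrahydrofuran ring closed last: intramolecular reductive etherification of the C-7 silyl ether onto the ring ketone of pyran-2,5-dione 13 (forms O–C7a, sets C7a–H and the cis fusion).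
2. 13 ⇐ Achmatowicz oxidative ring expansion of furyl carbinol 11 (furan → six-membered pyranone, the first ring), then lactol oxidation.
3. 11 ⇐ catalyst-controlled reduction of furyl ketone 10 ⇐ catalytic syn-selective direct aldol of 2-(hydroxyacetyl)furan 8 (furfural + CH2O) with enal 6.
4. 6 ⇐ Wittig two-carbon homologation of aldehyde 5 ⇐ (E)-crotyl alcohol by Sharpless epoxidation and C3-selective benzoate opening (erythro hydroxy benzoate).

## Route

Step 1
Reactants: 1 (E)-but-2-en-1-ol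
Product: 3 (2R,3S)-3,4-dihydroxybutan-2-yl benzoate, via epoxy alcohol 2 (not isolated)
Conditions: Ti(OiPr)4 (5 mol %), L-(+)-DIPT (6 mol %), t-BuOOH, 4 Å MS, CH2Cl2, −20 °C; then PhCO2H, Ti(OiPr)4 (1.5 equiv), rt
Reagents that add atoms: tert-butyl hydroperoxide, CC(C)(C)OO; benzoic acid, OC(=O)c1ccccc1
Why: Sharpless asymmetric epoxidation with L-tartrate gives the (2S,3S)-epoxide, and Ti(OiPr)4-mediated opening of the titanium-bound 2,3-epoxy alcohol by benzoic acid occurs at C3 with inversion, which sets the (R)-benzoate carbon and the (S)-carbinol carbon of the erythro side chain.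

Step 2
Reactants: 3 (2R,3S)-3,4-dihydroxybutan-2-yl benzoate
Product: 4 (2R,3S)-3,4-bis(triethylsilyloxy)butan-2-yl benzoate
Conditions: TESOTf, 2,6-lutidine, CH2Cl2, −78 °C
Reagents that add atoms: triethylsilyl trifluoromethanesulfonate, CC[Si](CC)(CC)OS(=O)(=O)C(F)(F)F
Why: Standard silyl ether formation, fast enough at −78 °C to outrun 1,2-benzoyl migration; no stereocenter is touched.

Step 3
Reactants: 4 (2R,3S)-3,4-bis(triethylsilyloxy)butan-2-yl benzoate
Product: 6 (2R,3S,4E)-6-oxo-3-(triethylsilyloxy)hex-4-en-2-yl benzoate, via silyloxy aldehyde 5 (not isolated)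
Conditions: (COCl)2, DMSO, CH2Cl2, −78 to −40 °C; Et3N, −78 °C; then Ph3P=CHCHO, −78 °C to rt
Reagents that add atoms: (triphenylphosphoranylidene)acetaldehyde, O=CC=P(c1ccccc1)(c1ccccc1)c1ccccc1
Why: Swern conditions cleave and oxidise the primary TES ether selectively over the secondary one, and the stabilised ylide traps the aldehyde in the same flask as the E-enal (one-pot Swern–Wittig), so the α-silyloxy center is not epimerised.

Step 4
Reactants: 7 furan-2-carbaldehyde (furfural)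
Product: 8 1-(furan-2-yl)-2-hydroxyethan-1-one
Conditions: (CH2O)n, thiazolium precatalyst (10 mol %), i-Pr2NEt (10 mol %), THF, 60 °C
Reagents that add atoms: formaldehyde (as paraformaldehyde), C=O
Why: NHC-catalysed cross-acyloin reaction (hydroxymethylation): the Breslow intermediate of furfural adds to formaldehyde; no stereocenter.

Step 5
Reactants: 6 (2R,3S,4E)-6-oxo-3-(triethylsilyloxy)hex-4-en-2-yl benzoate; 8 1-(furan-2-yl)-2-hydroxyethan-1-one
Product: 9 (2R,3S,4E,6S,7R)-8-(furan-2-yl)-6,7-dihydroxy-8-oxo-3-(triethylsilyloxy)oct-4-en-2-yl benzoate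
Conditions: (R,R)-ProPhenol (5 mol %), Et2Zn (10 mol %), 4 Å MS, THF, −35 °C
Reagents that add atoms: none
Why: Direct asymmetric aldol reaction of an α-hydroxy ketone under dinuclear zinc–ProPhenol catalysis: the zinc-bound enediolate adds 1,2 to the enal with ligand-controlled facial selectivity and gives the syn-diol, which sets C-7 (R) and C-6 (S) of 9.

Step 6
Reactants: 9 (2R,3S,4E,6S,7R)-8-(furan-2-yl)-6,7-dihydroxy-8-oxo-3-(triethylsilyloxy)oct-4-en-2-yl benzoate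
Product: 10 (2R,3S,4E,6S,7R)-8-(furan-2-yl)-8-oxo-3,6,7-tris(triethylsilyloxy)oct-4-en-2-yl benzoate
Conditions: TESOTf, 2,6-lutidine, CH2Cl2, −78 °C
Reagents that add atoms: triethylsilyl trifluoromethanesulfonate, CC[Si](CC)(CC)OS(=O)(=O)C(F)(F)F
Why: Standard silylation of both carbinols (alcohol silylation is much faster than enol silylation of the ketone at −78 °C with lutidine); no stereocenter is touched.

Step 7
Reactants: 10 (2R,3S,4E,6S,7R)-8-(furan-2-yl)-8-oxo-3,6,7-tris(triethylsilyloxy)oct-4-en-2-yl benzoate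
Product: 11 (2R,3S,4E,6S,7S,8R)-8-(furan-2-yl)-8-hydroxy-3,6,7-tris(triethylsilyloxy)oct-4-en-2-yl benzoate
Conditions: RuCl[(R,R)-TsDPEN](p-cymene) (3 mol %), HCO2Na, CTAB, H2O/CH2Cl2, rt
Reagents that add atoms: none
Why: Noyori–Ikariya asymmetric transfer hydrogenation of a 2-furyl ketone: the (R,R)-catalyst orients the furyl group by the CH/π contact and delivers hydride to give the (8R)-carbinol, anti to the neighbouring silyloxy carbon, under catalyst control (the C-7 descriptor changes from R to S only because the CIP priorities change).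

Step 8
Reactants: 11 (2R,3S,4E,6S,7S,8R)-8-(furan-2-yl)-8-hydroxy-3,6,7-tris(triethylsilyloxy)oct-4-en-2-yl benzoate
Product: 13 (2R,3S,4E,6S,7S)-7-[(2R)-3,6-dioxo-3,6-dihydro-2H-pyran-2-yl]-3,6,7-tris(triethylsilyloxy)hept-4-en-2-yl benzoate, via pyranone lactol 12 (not isolated)
Conditions: m-CPBA (1.05 equiv), CH2Cl2, 0 °C; then DMP, 0 °C to rt; used at once
Reagents that add atoms: 3-chloroperbenzoic acid, OOC(=O)c1cccc(Cl)c1
Why: Achmatowicz rearrangement: m-CPBA oxidises the furan (far more reactive than the deactivated E-alkene) to the cis-enedione, which closes on the carbinol oxygen to the six-membered pyranone hemiacetal (furan-to-pyranone ring expansion; the carbinol center is not touched), and Dess–Martin oxidation of the only free hydroxyl, the lactol, gives the keto lactone.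

Step 9
Reactants: 13 (2R,3S,4E,6S,7S)-7-[(2R)-3,6-dioxo-3,6-dihydro-2H-pyran-2-yl]-3,6,7-tris(triethylsilyloxy)hept-4-en-2-yl benzoate
Product: 15 (2R,3S,4E)-3-hydroxy-5-[(2S,3R,3aR,7aR)-3-hydroxy-5-oxo-2,3,3a,7a-tetrahydro-5H-furo[3,2-b]pyran-2-yl]pent-4-en-2-yl benzoate, via bis-TES ether 14 (not isolated)
Conditions: Et3SiH (5 equiv), TMSOTf (0.5 equiv), CH2Cl2, −78 to −40 °C; then aq. HF, MeCN, 0 °C
Reagents that add atoms: none
Why: Proposed new method: intramolecular reductive etherification on the ketone of a 2H-pyran-2,5(6H)-dione. The oxygen of the γ-silyloxy group adds to the TMSOTf-activated ketone (5-exo) to give a bicyclic silyl ketal, which ionises to a bicyclic oxocarbenium ion with the lactone ring still closed; Et3SiH then adds from the convex face, anti to the C3a–O bond, the only trajectory that leads to a cis-fused ring, so the new C-7a (R) has H cis to H-3a and O-1 carries the C-2 configuration unchanged. The closest known reactions are the silane/Lewis acid reductive etherification of silyl ethers with ketones and the ionic reduction of cyclic hemiketals; neither has been shown on a ketone that is part of a 4-oxo-2-enoate. The HF stage only removes the two remaining TES groups.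

## Compound list

1 | (E)-but-2-en-1-ol | C/C=C/CO | starting material
2 | [(2S,3S)-3-methyloxiran-2-yl]methanol | C[C@@H]1O[C@H]1CO | intermediate (not isolated)
3 | (2R,3S)-3,4-dihydroxybutan-2-yl benzoate | C[C@@H](OC(=O)c1ccccc1)[C@@H](O)CO | intermediate
4 | (2R,3S)-3,4-bis(triethylsilyloxy)butan-2-yl benzoate | C[C@@H](OC(=O)c1ccccc1)[C@@H](O[Si](CC)(CC)CC)CO[Si](CC)(CC)CC | intermediate
5 | (2R,3R)-4-oxo-3-(triethylsilyloxy)butan-2-yl benzoate | C[C@@H](OC(=O)c1ccccc1)[C@@H](O[Si](CC)(CC)CC)C=O | intermediate (not isolated)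
6 | (2R,3S,4E)-6-oxo-3-(triethylsilyloxy)hex-4-en-2-yl benzoate | C[C@@H](OC(=O)c1ccccc1)[C@@H](O[Si](CC)(CC)CC)/C=C/C=O | intermediate
7 | furan-2-carbaldehyde | O=Cc1ccco1 | starting material
8 | 1-(furan-2-yl)-2-hydroxyethan-1-one | O=C(CO)c1ccco1 | intermediate
9 | (2R,3S,4E,6S,7R)-8-(furan-2-yl)-6,7-dihydroxy-8-oxo-3-(triethylsilyloxy)oct-4-en-2-yl benzoate | C[C@@H](OC(=O)c1ccccc1)[C@@H](O[Si](CC)(CC)CC)/C=C/[C@H](O)[C@@H](O)C(=O)c1ccco1 | intermediate
10 | (2R,3S,4E,6S,7R)-8-(furan-2-yl)-8-oxo-3,6,7-tris(triethylsilyloxy)oct-4-en-2-yl benzoate | C[C@@H](OC(=O)c1ccccc1)[C@@H](O[Si](CC)(CC)CC)/C=C/[C@H](O[Si](CC)(CC)CC)[C@@H](O[Si](CC)(CC)CC)C(=O)c1ccco1 | intermediate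
11 | (2R,3S,4E,6S,7S,8R)-8-(furan-2-yl)-8-hydroxy-3,6,7-tris(triethylsilyloxy)oct-4-en-2-yl benzoate | C[C@@H](OC(=O)c1ccccc1)[C@@H](O[Si](CC)(CC)CC)/C=C/[C@H](O[Si](CC)(CC)CC)[C@@H](O[Si](CC)(CC)CC)[C@@H](O)c1ccco1 | intermediate
12 | (2R,3S,4E,6S,7S)-7-[(2R)-6-hydroxy-3-oxo-3,6-dihydro-2H-pyran-2-yl]-3,6,7-tris(triethylsilyloxy)hept-4-en-2-yl benzoate (anomeric mixture) | C[C@@H](OC(=O)c1ccccc1)[C@@H](O[Si](CC)(CC)CC)/C=C/[C@H](O[Si](CC)(CC)CC)[C@@H](O[Si](CC)(CC)CC)[C@H]1OC(O)C=CC1=O | intermediate (not isolated)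
13 | (2R,3S,4E,6S,7S)-7-[(2R)-3,6-dioxo-3,6-dihydro-2H-pyran-2-yl]-3,6,7-tris(triethylsilyloxy)hept-4-en-2-yl benzoate | C[C@@H](OC(=O)c1ccccc1)[C@@H](O[Si](CC)(CC)CC)/C=C/[C@H](O[Si](CC)(CC)CC)[C@@H](O[Si](CC)(CC)CC)[C@H]1OC(=O)C=CC1=O | intermediate
14 | (2R,3S,4E)-5-[(2S,3R,3aS,7aR)-5-oxo-3-(triethylsilyloxy)-2,3,3a,7a-tetrahydro-5H-furo[3,2-b]pyran-2-yl]-3-(triethylsilyloxy)pent-4-en-2-yl benzoate | C[C@@H](OC(=O)c1ccccc1)[C@@H](O[Si](CC)(CC)CC)/C=C/[C@@H]1O[C@@H]2C=CC(=O)O[C@@H]2[C@@H]1O[Si](CC)(CC)CC | intermediate (not isolated)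
15 | (2R,3S,4E)-3-hydroxy-5-[(2S,3R,3aR,7aR)-3-hydroxy-5-oxo-2,3,3a,7a-tetrahydro-5H-furo[3,2-b]pyran-2-yl]pent-4-en-2-yl benzoate | C[C@@H](OC(=O)c1ccccc1)[C@@H](O)/C=C/[C@@H]1O[C@@H]2C=CC(=O)O[C@@H]2[C@@H]1O | target

## Step count and risk

Total step count: 9. Longest linear sequence: 8 (steps 1–3, then 5–9).

**Step 9 (the proposed new step).** The oxocarbenium ion is destabilised by the conjugated lactone, and the keto lactone can tautomerise to a 5-hydroxy-2-pyranone or suffer conjugate reduction. The fallback uses known chemistry and closes the ring by SN2 instead of by hydride addition. It sets out from keto lactone 13. Luche reduction (NaBH4, CeCl3, MeOH/CH2Cl2, −78 °C) is expected to give mainly the trans allylic alcohol (2R,3S,4E,6S,7S)-7-[(2S,3S)-3-hydroxy-6-oxo-3,6-dihydro-2H-pyran-2-yl]-3,6,7-tris(triethylsilyloxy)hept-4-en-2-yl benzoate F1, the only free hydroxyl in the molecule. MsCl/Et3N at −20 °C converts it into the allylic mesylate (2R,3S,4E,6S,7S)-7-[(2R,3S)-3-(methanesulfonyloxy)-6-oxo-3,6-dihydro-2H-pyran-2-yl]-3,6,7-tris(triethylsilyloxy)hept-4-en-2-yl benzoate F2. HF·pyridine then removes the three TES groups to give the triol mesylate (2R,3S,4E,6S,7R)-3,6,7-trihydroxy-7-[(2R,3S)-3-(methanesulfonyloxy)-6-oxo-3,6-dihydro-2H-pyran-2-yl]hept-4-en-2-yl benzoate F3. On buffering with NaHCO3 in MeCN, the C-6 hydroxyl displaces the mesylate (5-exo-tet, inversion), which gives the cis-fused ring and comes back to the route at target 15.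

**Step 5.** Enals are little explored as acceptors in the zinc–ProPhenol hydroxy-ketone aldol, so rate and syn selectivity are uncertain. The fallback is an auxiliary-controlled boron aldol and sets out from enal 6. The boron enolate of (R)-4-benzyl-3-[(triethylsilyloxy)acetyl]oxazolidin-2-one (Bu2BOTf, i-Pr2NEt) gives the Evans syn adduct (4R)-4-benzyl-3-[(2R,3S,4E,6S,7R)-7-(benzoyloxy)-3-hydroxy-2,6-bis(triethylsilyloxy)oct-4-enoyl]-1,3-oxazolidin-2-one F4. TESOTf gives its silyl ether (4R)-4-benzyl-3-[(2R,3S,4E,6S,7R)-7-(benzoyloxy)-2,3,6-tris(triethylsilyloxy)oct-4-enoyl]-1,3-oxazolidin-2-one F5. MeNH(OMe)·HCl/AlMe3 gives the Weinreb amide (2R,3S,4E,6S,7R)-8-[methoxy(methyl)amino]-8-oxo-3,6,7-tris(triethylsilyloxy)oct-4-en-2-yl benzoate F6, and 2-furyllithium (furan, n-BuLi, −78 °C) comes back to the route at ketone 10; compounds 7, 8 and 9 are then not needed.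

**Step 7.** The required anti carbinol is the mismatched case with respect to the Felkin bias of the α-silyloxy ketone, so the transfer hydrogenation may be slow or poorly selective. The fallback uses the substrate bias and then inverts, and it sets out from ketone 10. L-Selectride (THF, −78 °C) gives the Felkin product, the epimeric alcohol (2R,3S,4E,6S,7S,8S)-8-(furan-2-yl)-8-hydroxy-3,6,7-tris(triethylsilyloxy)oct-4-en-2-yl benzoate F7. Mitsunobu inversion with chloroacetic acid (PPh3, DIAD) gives the chloroacetate (2R,3S,4E,6S,7S,8R)-8-(2-chloroacetoxy)-8-(furan-2-yl)-3,6,7-tris(triethylsilyloxy)oct-4-en-2-yl benzoate F8, and thiourea/NaHCO3 in EtOH removes the chloroacetyl group without touching the benzoate and comes back to the route at carbinol 11.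

## Further compounds

F1 | step 9 | (2R,3S,4E,6S,7S)-7-[(2S,3S)-3-hydroxy-6-oxo-3,6-dihydro-2H-pyran-2-yl]-3,6,7-tris(triethylsilyloxy)hept-4-en-2-yl benzoate | C[C@@H](OC(=O)c1ccccc1)[C@@H](O[Si](CC)(CC)CC)/C=C/[C@H](O[Si](CC)(CC)CC)[C@@H](O[Si](CC)(CC)CC)[C@H]1OC(=O)C=C[C@@H]1O
F2 | step 9 | (2R,3S,4E,6S,7S)-7-[(2R,3S)-3-(methanesulfonyloxy)-6-oxo-3,6-dihydro-2H-pyran-2-yl]-3,6,7-tris(triethylsilyloxy)hept-4-en-2-yl benzoate | C[C@@H](OC(=O)c1ccccc1)[C@@H](O[Si](CC)(CC)CC)/C=C/[C@H](O[Si](CC)(CC)CC)[C@@H](O[Si](CC)(CC)CC)[C@H]1OC(=O)C=C[C@@H]1OS(C)(=O)=O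
F3 | step 9 | (2R,3S,4E,6S,7R)-3,6,7-trihydroxy-7-[(2R,3S)-3-(methanesulfonyloxy)-6-oxo-3,6-dihydro-2H-pyran-2-yl]hept-4-en-2-yl benzoate | C[C@@H](OC(=O)c1ccccc1)[C@@H](O)/C=C/[C@H](O)[C@@H](O)[C@H]1OC(=O)C=C[C@@H]1OS(C)(=O)=O
F4 | step 5 | (4R)-4-benzyl-3-[(2R,3S,4E,6S,7R)-7-(benzoyloxy)-3-hydroxy-2,6-bis(triethylsilyloxy)oct-4-enoyl]-1,3-oxazolidin-2-one | C[C@@H](OC(=O)c1ccccc1)[C@@H](O[Si](CC)(CC)CC)/C=C/[C@H](O)[C@@H](O[Si](CC)(CC)CC)C(=O)N1[C@H](Cc2ccccc2)COC1=O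
F5 | step 5 | (4R)-4-benzyl-3-[(2R,3S,4E,6S,7R)-7-(benzoyloxy)-2,3,6-tris(triethylsilyloxy)oct-4-enoyl]-1,3-oxazolidin-2-one | C[C@@H](OC(=O)c1ccccc1)[C@@H](O[Si](CC)(CC)CC)/C=C/[C@H](O[Si](CC)(CC)CC)[C@@H](O[Si](CC)(CC)CC)C(=O)N1[C@H](Cc2ccccc2)COC1=O
F6 | step 5 | (2R,3S,4E,6S,7R)-8-[methoxy(methyl)amino]-8-oxo-3,6,7-tris(triethylsilyloxy)oct-4-en-2-yl benzoate | C[C@@H](OC(=O)c1ccccc1)[C@@H](O[Si](CC)(CC)CC)/C=C/[C@H](O[Si](CC)(CC)CC)[C@@H](O[Si](CC)(CC)CC)C(=O)N(C)OC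
F7 | step 7 | (2R,3S,4E,6S,7S,8S)-8-(furan-2-yl)-8-hydroxy-3,6,7-tris(triethylsilyloxy)oct-4-en-2-yl benzoate | C[C@@H](OC(=O)c1ccccc1)[C@@H](O[Si](CC)(CC)CC)/C=C/[C@H](O[Si](CC)(CC)CC)[C@@H](O[Si](CC)(CC)CC)[C@H](O)c1ccco1
F8 | step 7 | (2R,3S,4E,6S,7S,8R)-8-(2-chloroacetoxy)-8-(furan-2-yl)-3,6,7-tris(triethylsilyloxy)oct-4-en-2-yl benzoate | C[C@@H](OC(=O)c1ccccc1)[C@@H](O[Si](CC)(CC)CC)/C=C/[C@H](O[Si](CC)(CC)CC)[C@@H](O[Si](CC)(CC)CC)[C@@H](OC(=O)CCl)c1ccco1
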